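**Retrosynthetic overview**

1. Numbering (cembrane style): C1 is the ring-fusion carbon next to the lactone α-carbon C15, C2–C13 run round the 14-membered carbocycle, C14 is the O-bearing fusion carbon, C16 is the lactone C=O and C17 the exocyclic CH2.
2. The last C–C bond is C8–C9, closed by a nickel-catalysed reductive coupling of an (E)-alkenyl iodide (C8) with a primary alkyl bromide (C9). The enabling feature is that C8 is the methyl-bearing sp2 carbon of the 7E trisubstituted alkene and C9 an unbranched CH2 of the carbocycle, while the C11 chloride is secondary and flanked by quaternary C12, so it stays inert.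
3. The seco compound comes from fragment 1 (C9–C14 aldehyde carrying the finished chlorohydrin) and fragment 2 (allene C16/C15/C1–C8 carrying the alkenyl iodide) by allene hydroboration–allylboration (C1–C14 bond, anti), then hydroboration/oxidative lactonisation.
4. Fragment 1 gets C11/C12 from a Sharpless epoxidation and a titanium-directed chloride opening; fragment 2 comes from geranyl acetate by oxidative cleavage, alkyne homologation and hydrozirconation–iodination.
5. Ring order: γ-lactone first (step 19), 14-membered carbocycle second (step 21); α-methylenation and desilylation finish.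

Key step: step 21

Assumption: the aldehyde face chosen by the diisopinocampheylborane reagent is taken to follow the sense known for simple aliphatic aldehydes (borane from (−)-α-pinene giving the 14S carbinol), the remote C12 centre of the aldehyde not overriding it.

**Route**

Step 1
Reactants: 1 3-[(tert-butyldimethylsilyl)oxy]propanal
Product: 2 ethyl (2E)-5-[(tert-butyldimethylsilyl)oxy]-2-methylpent-2-enoate
Conditions: Ph3P=C(CH3)CO2Et, CH2Cl2, 23 °C
Reagents that add atoms: ethyl 2-(triphenylphosphoranylidene)propanoate CCOC(=O)C(C)=P(c1ccccc1)(c1ccccc1)c1ccccc1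
Why: Wittig olefination with a stabilised α-methyl ylide should give the (E)-trisubstituted enoate, whose geometry later fixes the C11/C12 relationship.

Step 2
Reactants: 2 ethyl (2E)-5-[(tert-butyldimethylsilyl)oxy]-2-methylpent-2-enoate
Product: 3 (2E)-5-[(tert-butyldimethylsilyl)oxy]-2-methylpent-2-en-1-ol
Conditions: iBu2AlH, CH2Cl2, −78 °C; Rochelle-salt work-up
Reagents that add atoms: none
Why: 1,2-reduction of the enoate with iBu2AlH should give the allylic alcohol needed for directed epoxidation without touching the alkene geometry or the silyl ether.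

Step 3
Reactants: 3 (2E)-5-[(tert-butyldimethylsilyl)oxy]-2-methylpent-2-en-1-ol
Product: 4 [(2R,3R)-3-{2-[(tert-butyldimethylsilyl)oxy]ethyl}-2-methyloxiran-2-yl]methanol
Conditions: Ti(OiPr)4, D-(−)-diethyl tartrate, t-BuOOH, 4 Å molecular sieves, CH2Cl2, −20 °C
Reagents that add atoms: tert-butyl hydroperoxide CC(C)(C)OO
Why: Sharpless asymmetric epoxidation; the D-(−)-tartrate complex should deliver oxygen to the face that gives the (2R,3R)-epoxide, setting C12 directly and C11 for later inversion.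

Step 4
Reactants: 4 [(2R,3R)-3-{2-[(tert-butyldimethylsilyl)oxy]ethyl}-2-methyloxiran-2-yl]methanol
Product: 5 (2R,3S)-5-[(tert-butyldimethylsilyl)oxy]-3-chloro-2-methylpentane-1,2-diol
Conditions: ClTi(OiPr)3, benzene, 23 °C; aqueous tartaric acid work-up
Reagents that add atoms: chlorotitanium triisopropoxide CC(C)O[Ti](Cl)(OC(C)C)OC(C)C
Why: titanium-chelated opening of a 2,3-epoxy alcohol should deliver chloride to C3 by SN2 with inversion, giving the 11S chloride and leaving the 12R tertiary alcohol untouched.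

Step 5
Reactants: 5 (2R,3S)-5-[(tert-butyldimethylsilyl)oxy]-3-chloro-2-methylpentane-1,2-diol
Product: 7 (2R)-2-{(1S)-3-[(tert-butyldimethylsilyl)oxy]-1-chloropropyl}-2-methyloxirane, via primary tosylate 6 (not isolated)
Conditions: TsCl, Et3N, Bu2SnO (cat.), CH2Cl2, 0 °C; then K2CO3, MeOH, 0 °C
Reagents that add atoms: none
Why: selective primary sulfonylation followed by Williamson closure (3-exo-tet) should give the terminal epoxide, because the tertiary alkoxide displaces the primary tosylate far faster than the hindered secondary chloride.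

Step 6
Reactants: 7 (2R)-2-{(1S)-3-[(tert-butyldimethylsilyl)oxy]-1-chloropropyl}-2-methyloxirane
Product: 8 (4R,5S)-7-[(tert-butyldimethylsilyl)oxy]-5-chloro-4-methylhept-1-en-4-ol
Conditions: CH2=CHMgBr, CuI (10 mol%), THF, −40 to −20 °C; NH4Cl quench at −20 °C
Reagents that add atoms: vinylmagnesium bromide C=C[Mg]Br
Why: copper-catalysed Grignard opening of the 2,2-disubstituted epoxide at its CH2 terminus should install the future C14 as a vinyl carbon; the cold quench keeps the magnesium alkoxide from closing onto C11.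

Step 7
Reactants: 8 (4R,5S)-7-[(tert-butyldimethylsilyl)oxy]-5-chloro-4-methylhept-1-en-4-ol
Product: 9 (4R,5S)-4,7-bis[(tert-butyldimethylsilyl)oxy]-5-chloro-4-methylhept-1-ene
Conditions: TBSOTf, 2,6-lutidine, CH2Cl2, 0 to 23 °C
Reagents that add atoms: tert-butyldimethylsilyl trifluoromethanesulfonate CC(C)(C)[Si](C)(C)OS(=O)(=O)C(F)(F)F
Why: silyl triflate silylation should cap the hindered tertiary alcohol, which blocks reversion of the chlorohydrin to an epoxide in all later basic steps.

Step 8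
Reactants: 9 (4R,5S)-4,7-bis[(tert-butyldimethylsilyl)oxy]-5-chloro-4-methylhept-1-ene
Product: 11 (3R,4S)-3,6-bis[(tert-butyldimethylsilyl)oxy]-4-chloro-3-methylhexanal, via ozonide 10 (not isolated)
Conditions: O3, CH2Cl2, −78 °C; then PPh3, −78 to 23 °C
Reagents that add atoms: ozone [O-][O+]=O
Why: ozonolysis with reductive work-up should cut the terminal alkene to the C14 aldehyde (fragment 1) without affecting the stereocentres.

Step 9
Reactants: 12 geranyl acetate
Product: 13 (2E)-5-(3,3-dimethyloxiran-2-yl)-3-methylpent-2-en-1-yl acetate (racemic at the oxirane)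
Conditions: mCPBA, CH2Cl2, 0 °C
Reagents that add atoms: 3-chloroperoxybenzoic acid OOC(=O)c1cccc(Cl)c1
Why: Prilezhaev epoxidation should take the electron-rich 6,7-alkene in preference to the 2,3-alkene, which is deactivated by the allylic acetate.

Step 10
Reactants: 13 (2E)-5-(3,3-dimethyloxiran-2-yl)-3-methylpent-2-en-1-yl acetate
Product: 14 (2E)-3-methyl-6-oxohex-2-en-1-yl acetate
Conditions: H5IO6, THF/H2O, 0 °C
Reagents that add atoms: water O
Why: periodic acid should hydrolyse the epoxide and cleave the resulting glycol (Malaprade-type cleavage) to the aldehyde, leaving the (2E)-alkene intact.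

Step 11
Reactants: 14 (2E)-3-methyl-6-oxohex-2-en-1-yl acetate
Product: 15 (2E)-3-methylhept-2-en-6-yn-1-ol
Conditions: dimethyl (1-diazo-2-oxopropyl)phosphonate, K2CO3, MeOH, 0 to 23 °C
Reagents that add atoms: dimethyl (1-diazo-2-oxopropyl)phosphonate CC(=O)C(=[N+]=[N-])P(=O)(OC)OC
Why: Ohira–Bestmann homologation should convert the aldehyde into the terminal alkyne, and the methanolic carbonate should remove the acetate in the same operation.

Step 12
Reactants: 15 (2E)-3-methylhept-2-en-6-yn-1-ol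
Product: 16 (2E)-3-methyloct-2-en-6-yn-1-ol
Conditions: n-BuLi (2.1 equiv), THF, −78 to 0 °C; then MeI (1.05 equiv), −78 to 23 °C
Reagents that add atoms: iodomethane CI
Why: acetylide alkylation of the alkoxide–acetylide dianion should occur on carbon, the lithium acetylide being the better nucleophile towards iodomethane in THF.

Step 13
Reactants: 16 (2E)-3-methyloct-2-en-6-yn-1-ol
Product: 18 (2E,6E)-7-iodo-3-methylocta-2,6-dien-1-ol, via alkenylzirconocene 17 (not isolated)
Conditions: Cp2Zr(H)Cl (3 equiv), THF, 50 °C; then I2, THF, 0 °C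
Reagents that add atoms: iodine II
Why: hydrozirconation–iodination; syn addition with thermodynamic equilibration under excess reagent should place zirconium on the methyl-bearing alkyne carbon, and iodinolysis with retention should give the (E)-2-iodo-2-alkene, fixing the 7E geometry and the C8 handle.

Step 14
Reactants: 18 (2E,6E)-7-iodo-3-methylocta-2,6-dien-1-ol
Product: 19 (2E,6E)-1-bromo-7-iodo-3-methylocta-2,6-diene
Conditions: CBr4, PPh3, CH2Cl2, 0 °C
Reagents that add atoms: carbon tetrabromide BrC(Br)(Br)Br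
Why: Appel bromination of the primary allylic alcohol should proceed without allylic transposition at low temperature.

Step 15
Reactants: 19 (2E,6E)-1-bromo-7-iodo-3-methylocta-2,6-diene
Product: 20 (5E,9E)-10-iodo-6-methylundeca-5,9-dien-2-yn-1-ol
Conditions: HC≡CCH2OH, CuI, NaI, K2CO3, DMF, 23 °C
Reagents that add atoms: prop-2-yn-1-ol C#CCO
Why: copper-mediated SN2 coupling of a terminal alkyne with the primary allylic bromide should give the skipped enyne, the alkenyl iodide being inert at room temperature.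

Step 16
Reactants: 20 (5E,9E)-10-iodo-6-methylundeca-5,9-dien-2-yn-1-ol
Product: 23 (5E,9E)-10-iodo-6-methylundeca-1,2,5,9-tetraene, via sulfonylhydrazine 21 (not isolated), via propargylic diazene 22 (not isolated)
Conditions: PPh3, EtO2CN=NCO2Et, 2-nitrobenzenesulfonylhydrazide, THF, −15 to 23 °C
Reagents that add atoms: none
Why: Myers allene synthesis; Mitsunobu N-alkylation, loss of sulfinic acid and retro-ene loss of N2 from the propargylic diazene should give the terminal allene (fragment 2) under neutral conditions.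

Step 17
Reactants: 23 (5E,9E)-10-iodo-6-methylundeca-1,2,5,9-tetraene; 11 (3R,4S)-3,6-bis[(tert-butyldimethylsilyl)oxy]-4-chloro-3-methylhexanal
Product: 25 (3R,4S,6R,7S)-6,9-bis[(tert-butyldimethylsilyl)oxy]-7-chloro-3-[(2E,6E)-7-iodo-3-methylocta-2,6-dien-1-yl]-6-methylnon-1-en-4-ol, via allylborane 24 (not isolated)
Conditions: (+)-(Ipc)2BH [from (−)-α-pinene and BH3·SMe2], THF, −25 to 23 °C; then 11, −78 to 23 °C; then NaOH, H2O2, 0 °C
Reagents that add atoms: none
Why: allene hydroboration–allylboration; boron should add to the terminal allene carbon, the allylborane should equilibrate by 1,3-boratropic shift to the (E)-isomer, and the chair transition state should then give the anti C1/C14 relationship, with the isopinocampheyl groups choosing the aldehyde face (14S, hence 1R).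

Step 18
Reactants: 25 (3R,4S,6R,7S)-6,9-bis[(tert-butyldimethylsilyl)oxy]-7-chloro-3-[(2E,6E)-7-iodo-3-methylocta-2,6-dien-1-yl]-6-methylnon-1-en-4-ol
Product: 27 (3R,4S,6R,7S)-6,9-bis[(tert-butyldimethylsilyl)oxy]-7-chloro-3-[(2E,6E)-7-iodo-3-methylocta-2,6-dien-1-yl]-6-methylnonane-1,4-diol, via bis-borane 26 (not isolated)
Conditions: 9-BBN (2.5 equiv), THF, 0 to 23 °C; then NaOH, H2O2, 0 °C
Reagents that add atoms: hydrogen peroxide OO
Why: hydroboration–oxidation; 9-BBN should select the monosubstituted vinyl group over both trisubstituted alkenes and place oxygen on the terminal carbon (future C16).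

Step 19
Reactants: 27 (3R,4S,6R,7S)-6,9-bis[(tert-butyldimethylsilyl)oxy]-7-chloro-3-[(2E,6E)-7-iodo-3-methylocta-2,6-dien-1-yl]-6-methylnonane-1,4-diol
Product: 28 (4R,5S)-5-{(2R,3S)-2,5-bis[(tert-butyldimethylsilyl)oxy]-3-chloro-2-methylpentyl}-4-[(2E,6E)-7-iodo-3-methylocta-2,6-dien-1-yl]oxolan-2-one
Conditions: TEMPO (20 mol%), PhI(OAc)2, CH2Cl2, 23 °C
Reagents that add atoms: none
Why: oxoammonium oxidation of the primary alcohol, lactol formation with the C14 hydroxyl and further oxidation should close the γ-lactone, the anti adduct giving the trans C1/C14 ring.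

Step 20
Reactants: 28 (4R,5S)-5-{(2R,3S)-2,5-bis[(tert-butyldimethylsilyl)oxy]-3-chloro-2-methylpentyl}-4-[(2E,6E)-7-iodo-3-methylocta-2,6-dien-1-yl]oxolan-2-one
Product: 29 (4R,5S)-5-{(2R,3S)-5-bromo-2-[(tert-butyldimethylsilyl)oxy]-3-chloro-2-methylpentyl}-4-[(2E,6E)-7-iodo-3-methylocta-2,6-dien-1-yl]oxolan-2-one
Conditions: Ph3PBr2, CH2Cl2, 0 to 23 °C
Reagents that add atoms: dibromotriphenylphosphorane BrP(Br)(c1ccccc1)(c1ccccc1)c1ccccc1
Why: direct silyl ether to bromide conversion through a silyloxyphosphonium ion should take only the primary silyl ether, the tertiary one being too hindered for SN2 displacement.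

Step 21
Reactants: 29 (4R,5S)-5-{(2R,3S)-5-bromo-2-[(tert-butyldimethylsilyl)oxy]-3-chloro-2-methylpentyl}-4-[(2E,6E)-7-iodo-3-methylocta-2,6-dien-1-yl]oxolan-2-one
Product: 30 (3aR,5E,9E,13S,14R,15aS)-14-[(tert-butyldimethylsilyl)oxy]-13-chloro-6,10,14-trimethyl-3a,4,7,8,11,12,13,14,15,15a-decahydrocyclotetradeca[b]furan-2(3H)-one
Conditions: NiI2 (30 mol%), 4,4′-di-tert-butyl-2,2′-bipyridine (30 mol%), NaI (0.5 equiv), Mn powder (6 equiv), DMPU/THF, 40 °C, syringe-pump addition of 29 (final 1 mM)
Reagents that add atoms: none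
Why: Proposed new method: zerovalent nickel (from NiI2, the bipyridine and Mn) should insert with retention into the C8–I bond, while a monovalent nickel species abstracts halogen from the primary C9 bromide (or the iodide formed in situ with NaI) to give the C9 radical, which is captured at the alkenylnickel centre and released by C(sp2)–C(sp3) reductive elimination from trivalent nickel. The closest known reaction type is the intermolecular nickel-catalysed reductive cross-electrophile coupling of alkenyl halides with primary alkyl halides, together with intramolecular versions that close small rings; closing a 14-membered ring this way is the untested element. The 14-membered carbocycle is closed in macrocyclic mode by intramolecular radical capture at nickel under pseudo-high dilution, helped by the two E-trisubstituted alkenes and the trans-lactone, which limit the conformations of the seco chain. No stereocentre is formed: the 7E geometry follows from the stereoretentive oxidative addition, and C1, C11, C12 and C14 are spectators. The step needs cross- over homo-coupling and C9 over C11 selectivity; the first comes from the different activation modes of the C(sp2)–I and C(sp3)–Br bonds, the second from the C11 chloride being secondary, hindered by quaternary C12 and a much poorer radical precursor. Lactone and silyl ethers should be tolerated, which is why the finished chlorohydrin can be carried through the ring closure, whereas a B-alkyl Suzuki closure would meet a γ-chloroalkylborane prone to cyclopropane formation under base.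

Step 22
Reactants: 30 (3aR,5E,9E,13S,14R,15aS)-14-[(tert-butyldimethylsilyl)oxy]-13-chloro-6,10,14-trimethyl-3a,4,7,8,11,12,13,14,15,15a-decahydrocyclotetradeca[b]furan-2(3H)-one
Product: 33 (3aR,5E,9E,13S,14R,15aS)-14-[(tert-butyldimethylsilyl)oxy]-13-chloro-6,10,14-trimethyl-3-methylidene-3a,4,7,8,11,12,13,14,15,15a-decahydrocyclotetradeca[b]furan-2(3H)-one, via Mannich base 31 (not isolated), via ammonium iodide 32 (not isolated)
Conditions: LiN(iPr)2, THF, −78 °C; CH2=NMe2+ I−, −78 to 23 °C; then MeI, THF, 23 °C; then NaHCO3 (aq), CH2Cl2, 23 °C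
Reagents that add atoms: N,N-dimethylmethylideneammonium iodide C=[N+](C)C.[I-]
Why: Eschenmoser methylenation; Mannich reaction of the lithium enolate, N-quaternisation and E1cB loss of trimethylamine should install the exocyclic methylene at C15, the only enolisable position.

Step 23
Reactants: 33 (3aR,5E,9E,13S,14R,15aS)-14-[(tert-butyldimethylsilyl)oxy]-13-chloro-6,10,14-trimethyl-3-methylidene-3a,4,7,8,11,12,13,14,15,15a-decahydrocyclotetradeca[b]furan-2(3H)-one
Product: 34 (3aR,5E,9E,13S,14R,15aS)-13-chloro-14-hydroxy-6,10,14-trimethyl-3-methylidene-3a,4,7,8,11,12,13,14,15,15a-decahydrocyclotetradeca[b]furan-2(3H)-one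
Conditions: HF (48% aq), MeCN, 0 to 23 °C
Reagents that add atoms: none
Why: acidic fluoride desilylation should free the tertiary alcohol without generating an alkoxide, so neither epoxide closure onto C11 nor conjugate addition to the methylene lactone is expected.

**Compound list**

1 | 3-[(tert-butyldimethylsilyl)oxy]propanal | O=CCCO[Si](C)(C)C(C)(C)C | starting material
2 | ethyl (2E)-5-[(tert-butyldimethylsilyl)oxy]-2-methylpent-2-enoate | CCOC(=O)/C(C)=C/CCO[Si](C)(C)C(C)(C)C | intermediate
3 | (2E)-5-[(tert-butyldimethylsilyl)oxy]-2-methylpent-2-en-1-ol | OC/C(C)=C/CCO[Si](C)(C)C(C)(C)C | intermediate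
4 | [(2R,3R)-3-{2-[(tert-butyldimethylsilyl)oxy]ethyl}-2-methyloxiran-2-yl]methanol | OC[C@@]1(C)O[C@@H]1CCO[Si](C)(C)C(C)(C)C | intermediate
5 | (2R,3S)-5-[(tert-butyldimethylsilyl)oxy]-3-chloro-2-methylpentane-1,2-diol | OC[C@@](C)(O)[C@@H](Cl)CCO[Si](C)(C)C(C)(C)C | intermediate
6 | (2R,3S)-5-[(tert-butyldimethylsilyl)oxy]-3-chloro-2-hydroxy-2-methylpentyl 4-methylbenzenesulfonate | Cc1ccc(cc1)S(=O)(=O)OC[C@@](C)(O)[C@@H](Cl)CCO[Si](C)(C)C(C)(C)C | intermediate
7 | (2R)-2-{(1S)-3-[(tert-butyldimethylsilyl)oxy]-1-chloropropyl}-2-methyloxirane | C1O[C@@]1(C)[C@@H](Cl)CCO[Si](C)(C)C(C)(C)C | intermediate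
8 | (4R,5S)-7-[(tert-butyldimethylsilyl)oxy]-5-chloro-4-methylhept-1-en-4-ol | C=CC[C@@](C)(O)[C@@H](Cl)CCO[Si](C)(C)C(C)(C)C | intermediate
9 | (4R,5S)-4,7-bis[(tert-butyldimethylsilyl)oxy]-5-chloro-4-methylhept-1-ene | C=CC[C@@](C)(O[Si](C)(C)C(C)(C)C)[C@@H](Cl)CCO[Si](C)(C)C(C)(C)C | intermediate
10 | 3-{(2R,3S)-2,5-bis[(tert-butyldimethylsilyl)oxy]-3-chloro-2-methylpentyl}-1,2,4-trioxolane (mixture at the trioxolane carbon) | C1OC(C[C@@](C)(O[Si](C)(C)C(C)(C)C)[C@@H](Cl)CCO[Si](C)(C)C(C)(C)C)OO1 | intermediate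
11 | (3R,4S)-3,6-bis[(tert-butyldimethylsilyl)oxy]-4-chloro-3-methylhexanal | O=CC[C@@](C)(O[Si](C)(C)C(C)(C)C)[C@@H](Cl)CCO[Si](C)(C)C(C)(C)C | intermediate
12 | geranyl acetate, (2E)-3,7-dimethylocta-2,6-dien-1-yl acetate | CC(=O)OC/C=C(C)/CCC=C(C)C | starting material
13 | (2E)-5-(3,3-dimethyloxiran-2-yl)-3-methylpent-2-en-1-yl acetate (racemic at the oxirane) | CC(=O)OC/C=C(C)/CCC1OC1(C)C | intermediate
14 | (2E)-3-methyl-6-oxohex-2-en-1-yl acetate | CC(=O)OC/C=C(C)/CCC=O | intermediate
15 | (2E)-3-methylhept-2-en-6-yn-1-ol | OC/C=C(C)/CCC#C | intermediate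
16 | (2E)-3-methyloct-2-en-6-yn-1-ol | OC/C=C(C)/CCC#CC | intermediate
17 | O,C-bis(chlorozirconocene) derivative of (2E,6E)-3-methylocta-2,6-dien-1-ol (zirconium on O and on C7) | Cl[Zr](OC/C=C(C)/CC/C=C(C)/[Zr](Cl)(C1C=CC=C1)C1C=CC=C1)(C1C=CC=C1)C1C=CC=C1 | intermediate
18 | (2E,6E)-7-iodo-3-methylocta-2,6-dien-1-ol | OC/C=C(C)/CC/C=C(C)/I | intermediate
19 | (2E,6E)-1-bromo-7-iodo-3-methylocta-2,6-diene | BrC/C=C(C)/CC/C=C(C)/I | intermediate
20 | (5E,9E)-10-iodo-6-methylundeca-5,9-dien-2-yn-1-ol | OCC#CC/C=C(C)/CC/C=C(C)/I | intermediate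
21 | N-[(5E,9E)-10-iodo-6-methylundeca-5,9-dien-2-yn-1-yl]-2-nitrobenzenesulfonohydrazide (alkyl on the sulfonylated nitrogen) | NN(CC#CC/C=C(C)/CC/C=C(C)/I)S(=O)(=O)c1ccccc1[N+](=O)[O-] | intermediate
22 | [(5E,9E)-10-iodo-6-methylundeca-5,9-dien-2-yn-1-yl]diazene | N=NCC#CC/C=C(C)/CC/C=C(C)/I | intermediate
23 | (5E,9E)-10-iodo-6-methylundeca-1,2,5,9-tetraene | C=C=CC/C=C(C)/CC/C=C(C)/I | intermediate
24 | [(2E,5E,9E)-10-iodo-6-methylundeca-2,5,9-trien-1-yl]bis(isopinocampheyl)borane (isopinocampheyl groups from (−)-α-pinene) | B(C/C=C/C/C=C(C)/CC/C=C(C)/I)([C@H]1C[C@H]2C[C@@H]([C@@H]1C)C2(C)C)[C@H]1C[C@H]2C[C@@H]([C@@H]1C)C2(C)C | intermediate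
25 | (3R,4S,6R,7S)-6,9-bis[(tert-butyldimethylsilyl)oxy]-7-chloro-3-[(2E,6E)-7-iodo-3-methylocta-2,6-dien-1-yl]-6-methylnon-1-en-4-ol | C=C[C@@H](C/C=C(C)/CC/C=C(C)/I)[C@@H](O)C[C@@](C)(O[Si](C)(C)C(C)(C)C)[C@@H](Cl)CCO[Si](C)(C)C(C)(C)C | intermediate
26 | 1-C,4-O-bis(9-borabicyclo[3.3.1]nonan-9-yl) derivative of diol 27 | B1(C2CCCC1CCC2)CC[C@@H](C/C=C(C)/CC/C=C(C)/I)[C@@H](OB1C2CCCC1CCC2)C[C@@](C)(O[Si](C)(C)C(C)(C)C)[C@@H](Cl)CCO[Si](C)(C)C(C)(C)C | intermediate
27 | (3R,4S,6R,7S)-6,9-bis[(tert-butyldimethylsilyl)oxy]-7-chloro-3-[(2E,6E)-7-iodo-3-methylocta-2,6-dien-1-yl]-6-methylnonane-1,4-diol | OCC[C@@H](C/C=C(C)/CC/C=C(C)/I)[C@@H](O)C[C@@](C)(O[Si](C)(C)C(C)(C)C)[C@@H](Cl)CCO[Si](C)(C)C(C)(C)C | intermediate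
28 | (4R,5S)-5-{(2R,3S)-2,5-bis[(tert-butyldimethylsilyl)oxy]-3-chloro-2-methylpentyl}-4-[(2E,6E)-7-iodo-3-methylocta-2,6-dien-1-yl]oxolan-2-one | O=C1C[C@@H](C/C=C(C)/CC/C=C(C)/I)[C@@H](O1)C[C@@](C)(O[Si](C)(C)C(C)(C)C)[C@@H](Cl)CCO[Si](C)(C)C(C)(C)C | intermediate
29 | (4R,5S)-5-{(2R,3S)-5-bromo-2-[(tert-butyldimethylsilyl)oxy]-3-chloro-2-methylpentyl}-4-[(2E,6E)-7-iodo-3-methylocta-2,6-dien-1-yl]oxolan-2-one | O=C1C[C@@H](C/C=C(C)/CC/C=C(C)/I)[C@@H](O1)C[C@@](C)(O[Si](C)(C)C(C)(C)C)[C@@H](Cl)CCBr | intermediate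
30 | (3aR,5E,9E,13S,14R,15aS)-14-[(tert-butyldimethylsilyl)oxy]-13-chloro-6,10,14-trimethyl-3a,4,7,8,11,12,13,14,15,15a-decahydrocyclotetradeca[b]furan-2(3H)-one | C1C(=O)O[C@H]2C[C@@](C)(O[Si](C)(C)C(C)(C)C)[C@@H](Cl)CC/C(C)=C/CC/C(C)=C/C[C@H]12 | intermediate
31 | 3-[(dimethylamino)methyl] derivative of 30 (mixture at C3) | CN(C)CC1C(=O)O[C@H]2C[C@@](C)(O[Si](C)(C)C(C)(C)C)[C@@H](Cl)CC/C(C)=C/CC/C(C)=C/C[C@H]12 | intermediate
32 | 3-[(trimethylammonio)methyl] derivative of 30, iodide (mixture at C3) | C[N+](C)(C)CC1C(=O)O[C@H]2C[C@@](C)(O[Si](C)(C)C(C)(C)C)[C@@H](Cl)CC/C(C)=C/CC/C(C)=C/C[C@H]12.[I-] | intermediate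
33 | (3aR,5E,9E,13S,14R,15aS)-14-[(tert-butyldimethylsilyl)oxy]-13-chloro-6,10,14-trimethyl-3-methylidene-3a,4,7,8,11,12,13,14,15,15a-decahydrocyclotetradeca[b]furan-2(3H)-one | C=C1C(=O)O[C@H]2C[C@@](C)(O[Si](C)(C)C(C)(C)C)[C@@H](Cl)CC/C(C)=C/CC/C(C)=C/C[C@H]12 | intermediate
34 | (3aR,5E,9E,13S,14R,15aS)-13-chloro-14-hydroxy-6,10,14-trimethyl-3-methylidene-3a,4,7,8,11,12,13,14,15,15a-decahydrocyclotetradeca[b]furan-2(3H)-one | C=C1C(=O)O[C@H]2C[C@@](C)(O)[C@@H](Cl)CC/C(C)=C/CC/C(C)=C/C[C@H]12 | target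

**Step count and risks**

Total step count: 23. Longest linear sequence: 15 steps (steps 1–8 then 17–23; steps 9–16 then 17–23 is equally long).

Steps most likely to fail:

1. Step 21 (Proposed new method). Intermolecular coupling may outrun ring closure (oligomerisation), either carbon–halogen bond may be reduced before coupling, or the alkylnickel may lose a β-hydride. The fallback sets out from 29 and comes back at 30, separating the two activation events with known chemistry. Finkelstein exchange (NaI, acetone, reflux) should give (4R,5S)-5-{(2R,3S)-2-[(tert-butyldimethylsilyl)oxy]-3-chloro-5-iodo-2-methylpentyl}-4-[(2E,6E)-7-iodo-3-methylocta-2,6-dien-1-yl]oxolan-2-one F1. Zinc insertion (Zn dust, LiCl, THF, 25–35 °C), which should be selective for the primary alkyl iodide over the alkenyl iodide at this temperature, would give the corresponding alkylzinc iodide F2. Slow addition of F2 to Pd(OAc)2/SPhos in THF/DMA at 50 °C should then close the ring by intramolecular Negishi coupling to 30.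

2. Step 17. Equilibration of the kinetic (Z)-allylborane to the (E)-isomer may be incomplete, eroding the anti relationship, or facial control by the borane may be poor. The fallback sets out from 20 and 11 and comes back at 25, replacing the boron allyl by a chromium allyl. Reduction of the propargylic alcohol with NaAlH2(OCH2CH2OMe)2 (THF, 0 °C) should give (2E,5E,9E)-10-iodo-6-methylundeca-2,5,9-trien-1-ol F3, and Appel bromination (CBr4, PPh3) the allylic bromide (2E,5E,9E)-1-bromo-10-iodo-6-methylundeca-2,5,9-triene F4. A catalytic asymmetric Nozaki–Hiyama allylation of 11 with F4 (CrCl2 10 mol%, a chiral tridentate bis(oxazolinyl)carbazole ligand, Mn powder, Me3SiCl, THF) should be anti-selective whatever the bromide geometry and give the silyl ether (3R,4S,6R,7S)-6,9-bis[(tert-butyldimethylsilyl)oxy]-7-chloro-3-[(2E,6E)-7-iodo-3-methylocta-2,6-dien-1-yl]-6-methyl-4-[(trimethylsilyl)oxy]non-1-ene F5. Brief treatment with citric acid in MeOH should then free 25.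

3. Step 20. The phosphorus dibromide may transfer bromine to an alkene or cleave the tertiary silyl ether. The fallback sets out from 28 and comes back at 29 in two separate operations. Buffered HF·pyridine (pyridine, THF, 0 °C) should remove only the primary silyl group to give (4R,5S)-5-{(2R,3S)-2-[(tert-butyldimethylsilyl)oxy]-3-chloro-5-hydroxy-2-methylpentyl}-4-[(2E,6E)-7-iodo-3-methylocta-2,6-dien-1-yl]oxolan-2-one F6, and Appel bromination (CBr4, PPh3, CH2Cl2, 0 °C) should convert it into 29.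

Further compounds
F1 | step 21 | (4R,5S)-5-{(2R,3S)-2-[(tert-butyldimethylsilyl)oxy]-3-chloro-5-iodo-2-methylpentyl}-4-[(2E,6E)-7-iodo-3-methylocta-2,6-dien-1-yl]oxolan-2-one | O=C1C[C@@H](C/C=C(C)/CC/C=C(C)/I)[C@@H](O1)C[C@@](C)(O[Si](C)(C)C(C)(C)C)[C@@H](Cl)CCI
F2 | step 21 | alkylzinc iodide derived from F1 (zinc on C9) | O=C1C[C@@H](C/C=C(C)/CC/C=C(C)/I)[C@@H](O1)C[C@@](C)(O[Si](C)(C)C(C)(C)C)[C@@H](Cl)CC[Zn]I
F3 | step 17 | (2E,5E,9E)-10-iodo-6-methylundeca-2,5,9-trien-1-ol | OC/C=C/C/C=C(C)/CC/C=C(C)/I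
F4 | step 17 | (2E,5E,9E)-1-bromo-10-iodo-6-methylundeca-2,5,9-triene | BrC/C=C/C/C=C(C)/CC/C=C(C)/I
F5 | step 17 | (3R,4S,6R,7S)-6,9-bis[(tert-butyldimethylsilyl)oxy]-7-chloro-3-[(2E,6E)-7-iodo-3-methylocta-2,6-dien-1-yl]-6-methyl-4-[(trimethylsilyl)oxy]non-1-ene | C=C[C@@H](C/C=C(C)/CC/C=C(C)/I)[C@@H](O[Si](C)(C)C)C[C@@](C)(O[Si](C)(C)C(C)(C)C)[C@@H](Cl)CCO[Si](C)(C)C(C)(C)C
F6 | step 20 | (4R,5S)-5-{(2R,3S)-2-[(tert-butyldimethylsilyl)oxy]-3-chloro-5-hydroxy-2-methylpentyl}-4-[(2E,6E)-7-iodo-3-methylocta-2,6-dien-1-yl]oxolan-2-one | O=C1C[C@@H](C/C=C(C)/CC/C=C(C)/I)[C@@H](O1)C[C@@](C)(O[Si](C)(C)C(C)(C)C)[C@@H](Cl)CCO
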